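The numbers in the tables were generated by integration for an exercise, and the scatter is random.

| flask | X | G | temperature | remark | time |
|---|---|---|---|---|---|
| zeta | 0.050 M | 15 mM (held) | 20 °C | the very flask that is asked about, followed so far |  |
| eta | 0.075 M | 15 mM (held) | 15 °C | run made earlier |  |
| flask | 0.050 M | 15 mM (held) | 20 °C |  | 15 min |

| zeta: time / min | zeta: Q / % | eta: time / min | eta: Q / % |
|---|---|---|---|
| 0.667 | 8.9 | 0.250 | 0.6 |
| 1.50 | 38.8 | 0.500 | 4.5 |
| 4.00 | 43.3 | 1.33 | 33.4 |
| 10.0 | 44.5 | 3.00 | 34.9 |

(scatter of a reading: 0.5 percentage points)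

- larch: at 15 min add X, 50.0 % of the amount charged, then wait 30 min
- maple: at 15 min raise the temperature by 20 K, then wait 30 min
- alder: at 15 min take out 90 % of the Q then present, then wait 30 min
- ash: change nothing and wait 30 min more

- at the start none of E is dissolved
- what is taken out of Q is counted as made
- the analysis behind the earlier runs scatters by 0.5 percentage points, standard deviation
- candidate steps: X + E -> Q + Z; X + E + Z -> Q + 2 Z; Q <-> L; G <-> E
- additions bring no volume worth counting

- Q, in percent of the X first charged, at 15 min
- the option that brings most further Q ("none" if no option brings more than 2 percentage points) (larch / maple / alder / ash / none)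
- Q present, with what was taken out counted in, in percent of the X first charged, after larch
- Q present, with what was taken out counted in, in percent of the X first charged, after alder

Slowness comes first: in zeta, Q stands at 8.9 % of the charge after 0.667 min, a climb of 0.133 min⁻¹. Up to 1.50 min the curve steepens to 0.359 min⁻¹, which is 2.70 times the opening slope. That is the look of the candidate step in which Z speeds its own making. Then comes the knee: up to 4.00 min the climb is 0.0180 min⁻¹.

I follow one molecule of X. Once reacted it stands at the fork Q <-> L, which I assume is quick against these minutes. I call the last zeta reading, 44.5 %, the Q share: the chance that a reacted molecule of X is found as Q rather than L. This is thermodynamic control. On straight lines between readings, the curve crosses half that level at 1.04 min.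

For maple I need the odds. As read, they are 0.802 in zeta and 0.536 in eta, a factor of 1.50. The two runs differ in the charge of X as well as in temperature, but I assume that this factor belongs to the step from 15 °C to 20 °C. I let 20 K count as 4 such steps.

- now: 44.5 %
- ash: no gain
- larch, s on the enlarged charge: 66.8 %
- alder, the part taken out plus s of what stays: 66.7 %
- maple: odds 4.01, so 80.0 %

So maple gains 36 percentage points against 22 points for larch.

The forecast gives 44.7 %, maple, 67 % and 66.9 %, on this ground: “the plateau is the fast Q ⇌ L equilibrium”. Its maple level is 78 %, mine 80.0 %.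

The flask holds Q at 43.5 % at 15 min. Maple brings 29 points, against 22 points for larch, 22 points for alder and 0 points for ash, so maple leads; larch ends at 65.2 % and alder at 65.6 %. Q and L relax with a half-life of 2.06 s, short against 15 min. Dividing the zeta reading at 1.50 min by s says 87.2 % of the charge has reacted; the flask holds X 14.7 % at 1.50 min.

    X + E → Q + Z (k = 0.0690 L mol⁻¹ s⁻¹, Ea = 48.0 kJ mol⁻¹)
    X + E + Z → Q + 2 Z (k = 87.0 L² mol⁻² s⁻¹, Ea = 37.0 kJ mol⁻¹)
    Q ⇌ L (K = 1.30, k = 0.190 s⁻¹, Ea = 65.0 kJ mol⁻¹, ΔH = −47.0 kJ mol⁻¹)
    G ⇌ E, rate k4*(csat - [E]) (kL = 5.40 s⁻¹)
    (constants at 20 °C)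

A neighbouring flask, at −5 °C, lies 5 such steps below zeta, so s gives it odds of 0.107 and a Q share of 9.68 %. Computed, that neighbouring flask holds Q at 11.3 %.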